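**Retrosynthetic overview**

1. Target 15 is the all-trans 2,5-diaryl-3,4-dimethyloxolane. The C2–aryl bond is cut first: Friedel–Crafts arylation of the oxocarbenium ion from lactol 12 with 2,6-dimethoxyphenol 13, anti to the C3 methyl. C2 is then traced back to the lactone carbonyl of 11.
2. Lactone 11 comes from cyclobutanone 10 by taking out O1; in the forward sense this is a Baeyer–Villiger oxidation in which the benzylic carbon C5 migrates with retention.
3. The plan rests on one feature: the chain C5–C4–C3–C2 of the oxolane ring, with trans methyl groups on C3 and C4, is (E)-but-2-ene (C3, C4 and both methyls) bridged by a two-carbon arylketene unit (C5 carrying the aryl, C2 as carbonyl carbon). Hence 10 comes from the keteniminium ion of amide 6 and (E)-but-2-ene 7 by [2+2], forming C2–C3 and C4–C5.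
4. Amide 6 comes from acid 1 by benzylation, saponification and acylation of trans-2,5-dimethylpyrrolidine 4.
5. Ring order: cyclobutane (step 4), then oxolan-2-one by ring expansion (step 5); the second aryl ring is attached last to the finished oxolane.

Key step: step 4

Assumption: the auxiliary enantiomer used is the one that steers (E)-but-2-ene onto the face of the keteniminium ion that leads to the (3S,4S) ring; both enantiomers of amine 4 are equally available.

**Route**

Step 1
Reactants: 1 (4-hydroxy-3,5-dimethoxyphenyl)acetic acid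
Product: 2 benzyl [4-(benzyloxy)-3,5-dimethoxyphenyl]acetate
Conditions: BnBr (2.5 equiv), K2CO3, DMF, 60 °C
Reagents that add atoms: benzyl bromide, BrCc1ccccc1
Why: Williamson etherification of the phenoxide and SN2 O-alkylation of the carboxylate occur together, so both acidic OH groups are benzylated and no selectivity is needed.

Step 2
Reactants: 2 benzyl [4-(benzyloxy)-3,5-dimethoxyphenyl]acetate
Product: 3 [4-(benzyloxy)-3,5-dimethoxyphenyl]acetic acid
Conditions: LiOH·H2O, THF/H2O, rt; then 1 M HCl
Reagents that add atoms: lithium hydroxide (hydroxide oxygen), [Li+].[OH-]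
Why: saponification (acyl–oxygen ester hydrolysis) cleaves only the benzyl ester, the aryl benzyl ether being inert to hydroxide.

Step 3
Reactants: 3 [4-(benzyloxy)-3,5-dimethoxyphenyl]acetic acid; 4 trans-2,5-dimethylpyrrolidine, where the enantiomer is selected for the (3S,4S) ring in step 4
Product: 6 2-[4-(benzyloxy)-3,5-dimethoxyphenyl]-1-(trans-2,5-dimethylpyrrolidin-1-yl)ethan-1-one, via acid chloride 5 (not isolated)
Conditions: (COCl)2, cat. DMF, CH2Cl2, 0 °C → rt, evaporate; then 4, Et3N, CH2Cl2, 0 °C → rt
Reagents that add atoms: none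
Why: Schotten–Baumann-type acylation through the acid chloride is the dependable way to acylate a hindered 2,5-disubstituted pyrrolidine, and the stereocentres of the amine are not touched.

Step 4
Reactants: 6 2-[4-(benzyloxy)-3,5-dimethoxyphenyl]-1-(trans-2,5-dimethylpyrrolidin-1-yl)ethan-1-one; 7 (E)-but-2-ene
Product: 10 (2S,3S,4S)-2-[4-(benzyloxy)-3,5-dimethoxyphenyl]-3,4-dimethylcyclobutan-1-one, via keteniminium triflate 8 (not isolated), via cyclobutaniminium triflate 9 (not isolated)
Conditions: Tf2O (slow addition), 2,4,6-collidine, 7 (excess, condensed in), ClCH2CH2Cl, −20 °C → 70 °C, sealed vessel; then aq NaHCO3, CH2Cl2, rt → 40 °C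
Reagents that add atoms: water, O
Why: Tf2O O-triflylates the amide and collidine removes a benzylic proton to give keteniminium ion 8, whose electrophilic central carbon (later C2 of the oxolane) is attacked by the alkene while the aryl-bearing carbon (later C5) closes onto the developing cationic carbon before C–C rotation can occur, which is the known polar, asynchronous keteniminium–alkene [2+2] cycloaddition. The cyclobutane ring is thus closed intermolecularly by two C–C bonds (C2–C3 and C4–C5 in oxolane numbering), the second by collapse of the enamine-like carbon onto the incipient secondary cation within the same encounter. The two methyl-bearing centres are set together: their trans relation follows from suprafacial transfer of the E geometry, and their absolute (S,S) sense from the C2-symmetric 2,5-dimethylpyrrolidine, one methyl group of which blocks one side of the keteniminium carbon so that the alkene can bind through only one of its enantiotopic faces. The aryl-bearing centre is not under kinetic control, because it lies α to the iminium and then to the ketone and should equilibrate during the bicarbonate hydrolysis of 9 to the 2,3-trans arrangement; the all-trans isomer is the most stable since the non-enolisable β-carbon anchors both of its neighbours. The step needs reactivity toward an unactivated alkene, which the cationic keteniminium ion has and an arylketene lacks, and facial selectivity, which rests on the auxiliary; excess alkene and slow addition of Tf2O keep the electron-rich ring of a second molecule from competing for 8.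

Step 5
Reactants: 10 (2S,3S,4S)-2-[4-(benzyloxy)-3,5-dimethoxyphenyl]-3,4-dimethylcyclobutan-1-one
Product: 11 (3S,4S,5S)-5-[4-(benzyloxy)-3,5-dimethoxyphenyl]-3,4-dimethyloxolan-2-one
Conditions: mCPBA (1.2 equiv), CH2Cl2, 0 °C → rt
Reagents that add atoms: 3-chloroperoxybenzoic acid (mCPBA), O=C(OO)c1cccc(Cl)c1
Why: Baeyer–Villiger oxidation is fast for a strained cyclobutanone, and the electron-rich benzylic carbon should migrate in preference to the methyl-bearing secondary carbon and with retention, so O1 enters between C2 and C5 and all three stereocentres are carried over unchanged.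

Step 6
Reactants: 11 (3S,4S,5S)-5-[4-(benzyloxy)-3,5-dimethoxyphenyl]-3,4-dimethyloxolan-2-one
Product: 12 (3S,4S,5S)-5-[4-(benzyloxy)-3,5-dimethoxyphenyl]-3,4-dimethyloxolan-2-ol (both anomers)
Conditions: i-Bu2AlH (DIBAL-H, 1.1 equiv), CH2Cl2, −78 °C; then aq potassium sodium tartrate (KNaC4H4O6)
Reagents that add atoms: none
Why: partial reduction of the lactone with DIBAL-H stops at the tetrahedral aluminium hemiacetal at −78 °C and gives the lactol on hydrolysis; the anomeric centre is left unset because it is planarised in the next step.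

Step 7
Reactants: 12 (3S,4S,5S)-5-[4-(benzyloxy)-3,5-dimethoxyphenyl]-3,4-dimethyloxolan-2-ol; 13 2,6-dimethoxyphenol
Product: 14 4-[(2S,3S,4S,5S)-5-[4-(benzyloxy)-3,5-dimethoxyphenyl]-3,4-dimethyloxolan-2-yl]-2,6-dimethoxyphenol
Conditions: 13 (2 equiv), BF3·OEt2 (2 equiv), CH2Cl2, −78 → −20 °C
Reagents that add atoms: none
Why: BF3·OEt2 ionises the lactol to the cyclic oxocarbenium ion, which is captured in a Friedel–Crafts alkylation by the position para to the hydroxyl of 13 (both ortho positions carry methoxy groups); the arene adds to C2 anti to the adjacent C3 methyl, which sets C2 as S and completes the all-trans array, also the thermodynamically preferred one should the benzylic ether centres equilibrate under the Lewis acid.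

Step 8
Reactants: 14 4-[(2S,3S,4S,5S)-5-[4-(benzyloxy)-3,5-dimethoxyphenyl]-3,4-dimethyloxolan-2-yl]-2,6-dimethoxyphenol
Product: 15 4,4'-[(2S,3S,4S,5S)-3,4-dimethyloxolane-2,5-diyl]bis(2,6-dimethoxyphenol)
Conditions: H2 (1 atm), Pd/C, EtOAc, rt, stopped after uptake of one equivalent
Reagents that add atoms: none
Why: catalytic hydrogenolysis of the aryl benzyl ether is much faster than cleavage of the benzylic C–O bonds of the oxolane, so the second phenol should be freed without touching the ring or its four stereocentres.

**Compound list**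

1 | (4-hydroxy-3,5-dimethoxyphenyl)acetic acid | COc1cc(CC(=O)O)cc(OC)c1O | starting material
2 | benzyl [4-(benzyloxy)-3,5-dimethoxyphenyl]acetate | COc1cc(CC(=O)OCc2ccccc2)cc(OC)c1OCc1ccccc1 | intermediate
3 | [4-(benzyloxy)-3,5-dimethoxyphenyl]acetic acid | COc1cc(CC(=O)O)cc(OC)c1OCc1ccccc1 | intermediate
4 | trans-2,5-dimethylpyrrolidine (one enantiomer, drawn without its configuration here and in 6, 8 and 9) | CC1CCC(C)N1 | starting material
5 | [4-(benzyloxy)-3,5-dimethoxyphenyl]acetyl chloride | COc1cc(CC(=O)Cl)cc(OC)c1OCc1ccccc1 | intermediate (not isolated)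
6 | 2-[4-(benzyloxy)-3,5-dimethoxyphenyl]-1-(trans-2,5-dimethylpyrrolidin-1-yl)ethan-1-one | CC1CCC(C)N1C(=O)Cc1cc(OC)c(OCc2ccccc2)c(OC)c1 | intermediate
7 | (E)-but-2-ene | C/C=C/C | starting material
8 | trans-1-{2-[4-(benzyloxy)-3,5-dimethoxyphenyl]ethenylidene}-2,5-dimethylpyrrolidin-1-ium trifluoromethanesulfonate (keteniminium triflate) | CC1CCC(C)[N+]1=C=Cc1cc(OC)c(OCc2ccccc2)c(OC)c1.[O-]S(=O)(=O)C(F)(F)F | intermediate (not isolated)
9 | trans-1-{(3S,4S)-2-[4-(benzyloxy)-3,5-dimethoxyphenyl]-3,4-dimethylcyclobutylidene}-2,5-dimethylpyrrolidin-1-ium trifluoromethanesulfonate (epimers at the aryl-bearing ring carbon) | CC1CCC(C)[N+]1=C2C(c3cc(OC)c(OCc4ccccc4)c(OC)c3)[C@@H](C)[C@@H]2C.[O-]S(=O)(=O)C(F)(F)F | intermediate (not isolated)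
10 | (2S,3S,4S)-2-[4-(benzyloxy)-3,5-dimethoxyphenyl]-3,4-dimethylcyclobutan-1-one | O=C1[C@H](c2cc(OC)c(OCc3ccccc3)c(OC)c2)[C@@H](C)[C@@H]1C | intermediate
11 | (3S,4S,5S)-5-[4-(benzyloxy)-3,5-dimethoxyphenyl]-3,4-dimethyloxolan-2-one | O=C1O[C@H](c2cc(OC)c(OCc3ccccc3)c(OC)c2)[C@@H](C)[C@@H]1C | intermediate
12 | (3S,4S,5S)-5-[4-(benzyloxy)-3,5-dimethoxyphenyl]-3,4-dimethyloxolan-2-ol (both anomers) | OC1O[C@H](c2cc(OC)c(OCc3ccccc3)c(OC)c2)[C@@H](C)[C@@H]1C | intermediate
13 | 2,6-dimethoxyphenol | COc1cccc(OC)c1O | starting material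
14 | 4-[(2S,3S,4S,5S)-5-[4-(benzyloxy)-3,5-dimethoxyphenyl]-3,4-dimethyloxolan-2-yl]-2,6-dimethoxyphenol | COc1cc([C@H]2O[C@H](c3cc(OC)c(OCc4ccccc4)c(OC)c3)[C@@H](C)[C@@H]2C)cc(OC)c1O | intermediate
15 | 4,4'-[(2S,3S,4S,5S)-3,4-dimethyloxolane-2,5-diyl]bis(2,6-dimethoxyphenol) | COc1cc([C@H]2O[C@H](c3cc(OC)c(O)c(OC)c3)[C@@H](C)[C@@H]2C)cc(OC)c1O | target

**Step count**

Total step count: 8. Longest linear sequence: 8 steps (1 → 15).

**Steps most likely to fail**

Step 4 (keteniminium [2+2]). The keteniminium ion may be consumed by the electron-rich aryl ring of a second molecule faster than the gaseous, weakly nucleophilic trans-alkene captures it, and the auxiliary may discriminate the alkene faces incompletely. If the 2,3-cis epimer survives hydrolysis, a catalytic amount of DBU in CH2Cl2 should complete the equilibration. The fallback abandons the cycloaddition, sets out from 13 and comes back at lactone 11. Para-formylation of 13 (hexamethylenetetramine, CF3CO2H, reflux; aq HCl) gives 4-hydroxy-3,5-dimethoxybenzaldehyde F1, which is benzylated (BnBr, K2CO3, DMF) to 4-(benzyloxy)-3,5-dimethoxybenzaldehyde F2. Asymmetric crotylboration with the (E)-crotyldiisopinocampheylborane that adds to the Si face of the aldehyde (from (−)-Ipc2BOMe, 7, n-BuLi, KOt-Bu, BF3·OEt2, THF, −78 °C; then NaOH, H2O2) should give the anti alcohol (1S,2S)-1-[4-(benzyloxy)-3,5-dimethoxyphenyl]-2-methylbut-3-en-1-ol F3. Hydroboration–oxidation (9-BBN, THF; NaOH, H2O2) gives (1S,2S)-1-[4-(benzyloxy)-3,5-dimethoxyphenyl]-2-methylbutane-1,4-diol F4. Oxidative lactonisation selective for the primary alcohol (TEMPO, PhI(OAc)2, CH2Cl2) gives (4S,5S)-5-[4-(benzyloxy)-3,5-dimethoxyphenyl]-4-methyloxolan-2-one F5. Enolate methylation anti to the C4 methyl (LiN(i-Pr)2, MeI, THF, −78 °C) delivers 11.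

Step 5 (Baeyer–Villiger). The methyl-bearing α-carbon may migrate in competition with the benzylic one, and the peracid may attack the trioxygenated ring. The fallback inserts the oxygen photochemically, sets out from 10 and comes back at 14, bypassing 11 and 12. Irradiation of 10 in degassed methanol (Pyrex-filtered medium-pressure Hg lamp, rt) should cleave the weaker benzylic bond to the carbonyl carbon, reclose the acyl–benzyl biradical on oxygen to the cyclic oxacarbene and insert it into the O–H bond of methanol. This is the known photochemical ring expansion of cyclobutanones, and it should give (3S,4S,5S)-5-[4-(benzyloxy)-3,5-dimethoxyphenyl]-2-methoxy-3,4-dimethyloxolane F6 as an anomeric mixture. F6 then takes the place of lactol 12 in the BF3·OEt2 arylation with 13 and gives 14; any loss of configuration at the benzylic centre would be corrected there by Lewis-acid equilibration to the all-trans isomer.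

Step 7 (arylation of the lactol). The phenol may react through oxygen or through a ring position other than the para carbon, the lactol may self-condense, and the Lewis acid may open the ring at the benzylic ether. The fallback attaches the second aryl group as a nucleophile to the lactone, sets out from 11 (aryl partner from 13) and comes back at target 15. Bromination of 13 para to the hydroxyl (NBS, CH2Cl2, −40 °C → rt) gives 4-bromo-2,6-dimethoxyphenol F7, and benzylation (BnBr, K2CO3, DMF) gives 2-(benzyloxy)-5-bromo-1,3-dimethoxybenzene F8. Bromine–lithium exchange (n-BuLi, THF, −78 °C) and addition of the aryllithium to 11 gives the hemiketal (3S,4S,5S)-2,5-bis[4-(benzyloxy)-3,5-dimethoxyphenyl]-3,4-dimethyloxolan-2-ol F9. Reductive deoxygenation (Et3SiH, BF3·OEt2, CH2Cl2, −78 → 0 °C), run so that the benzylic ether centres can equilibrate to the thermodynamic arrangement, should give (2S,3S,4S,5S)-2,5-bis[4-(benzyloxy)-3,5-dimethoxyphenyl]-3,4-dimethyloxolane F10. Hydrogenolysis of both benzyl ethers (H2, Pd/C, EtOAc) gives 15.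

**Further compounds**

F1 | step 4 | 4-hydroxy-3,5-dimethoxybenzaldehyde | COc1cc(C=O)cc(OC)c1O
F2 | step 4 | 4-(benzyloxy)-3,5-dimethoxybenzaldehyde | COc1cc(C=O)cc(OC)c1OCc1ccccc1
F3 | step 4 | (1S,2S)-1-[4-(benzyloxy)-3,5-dimethoxyphenyl]-2-methylbut-3-en-1-ol | O[C@H](c1cc(OC)c(OCc2ccccc2)c(OC)c1)[C@@H](C)C=C
F4 | step 4 | (1S,2S)-1-[4-(benzyloxy)-3,5-dimethoxyphenyl]-2-methylbutane-1,4-diol | O[C@H](c1cc(OC)c(OCc2ccccc2)c(OC)c1)[C@@H](C)CCO
F5 | step 4 | (4S,5S)-5-[4-(benzyloxy)-3,5-dimethoxyphenyl]-4-methyloxolan-2-one | O=C1O[C@H](c2cc(OC)c(OCc3ccccc3)c(OC)c2)[C@@H](C)C1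
F6 | step 5 | (3S,4S,5S)-5-[4-(benzyloxy)-3,5-dimethoxyphenyl]-2-methoxy-3,4-dimethyloxolane (both anomers) | COC1O[C@H](c2cc(OC)c(OCc3ccccc3)c(OC)c2)[C@@H](C)[C@@H]1C
F7 | step 7 | 4-bromo-2,6-dimethoxyphenol | COc1cc(Br)cc(OC)c1O
F8 | step 7 | 2-(benzyloxy)-5-bromo-1,3-dimethoxybenzene | COc1cc(Br)cc(OC)c1OCc1ccccc1
F9 | step 7 | (3S,4S,5S)-2,5-bis[4-(benzyloxy)-3,5-dimethoxyphenyl]-3,4-dimethyloxolan-2-ol | COc1cc(C2(O)O[C@H](c3cc(OC)c(OCc4ccccc4)c(OC)c3)[C@@H](C)[C@@H]2C)cc(OC)c1OCc1ccccc1
F10 | step 7 | (2S,3S,4S,5S)-2,5-bis[4-(benzyloxy)-3,5-dimethoxyphenyl]-3,4-dimethyloxolane | COc1cc([C@H]2O[C@H](c3cc(OC)c(OCc4ccccc4)c(OC)c3)[C@@H](C)[C@@H]2C)cc(OC)c1OCc1ccccc1
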